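**Conventions.** Oxolane: O1, C2 (aryl), C3 (CH2OH), C4 (OH and benzyl), C5. Dihydrobenzofuran: primed locants (O1', C2', C3'; C5' is bonded to C2). Ring A is the guaiacyl ring of the C4 benzyl group, ring B the benzo ring of the dihydrobenzofuran, ring C the guaiacyl ring on C2'. In names, BnV = 4-(benzyloxy)-3-methoxyphenyl and DBF = (2R,3R)-3-[(benzyloxy)methyl]-2-[4-(benzyloxy)-3-methoxyphenyl]-7-methoxy-2,3-dihydro-1-benzofuran-5-yl. Compound numbers are those of the steps.

## Analysis of the target

Target 26 is a sesquilignan. Its oxolane carries a hydroxyl and the ring A benzyl group on C4, a hydroxymethyl on C3 and, on C2, ring B of a 2-aryl-3-(hydroxymethyl)-7-methoxy-2,3-dihydrobenzofuran whose C2' bears ring C. There are five stereocentres in two clusters: (2R,3R,4S) on the oxolane and (2'R,3'R) on the dihydrobenzofuran. On the oxolane the C2 aryl, the C3 CH2OH and the C4 benzyl carbon lie on one face, with C3–H and the C4 hydroxyl on the other; on the dihydrobenzofuran the aryl and CH2OH are cis. The two clusters are separated by ring B, so neither can direct the other and each must be set with absolute control before the halves are joined. Both rings hold their substituents in the less stable cis arrangement. C2 and C2' are benzylic ether carbons para to an oxygen, so acid can ionise and epimerise them and forcing hydrogenolysis can cleave them; the two phenols are oxidation-prone, and an ester precursor at C3' would epimerise with base. The main difficulty is a fully substituted carbinol carbon (C4) of defined configuration next to two further contiguous centres, all cis, to be assembled under near-neutral conditions. The strategy rests on the cis relation of the C3 carbon arm and the ring A benzylic carbon on C4: joined through oxygen they form a γ-lactone, which makes the oxolane one ring of a cis-fused 3,7-dioxabicyclo[3.3.0]octan-2-one with the C2 aryl on its concave face and C2–H five atoms from C3.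

## Retrosynthetic reasoning

**26 ⇒ 25 ⇒ 24 ⇒ 23.** The last operations are kept reductive and neutral. Silyl ether 25 only masks the C4 hydroxyl. Its C3 hydroxymethyl is taken back to the carboxyl of acid 24, and joining that carboxyl oxygen to the ring A benzylic carbon gives lactone 23, with the phenols and the C3' alcohol as benzyl ethers. No skeletal bond is cut; the gain is that the flexible oxolane becomes part of a rigid bicycle. Forward, hydrogenolysis must cleave the lactone C–O bond at the ring A benzylic carbon and three benzyl ethers but spare C2–O1 and C2'–O1', and a carboxylic acid must then be reduced beside free phenols.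

**23 ⇒ 22 (C2–C3).** This bond joins the two stereocentres still to be made, and cutting it leaves only an ether chain on C4 and a diazo group on the lactone α-carbon. Cutting O1–C2 instead would call for a benzylic cation under acid, and cutting C3–C4 would place the bond formation at the fully substituted carbon. Forward, the carbenoid from 22 must insert into the benzylic ether C–H, close the oxolane and set C2 and C3 in one step.

**22 ⇒ 20 ⇒ 19.** The diazo group comes from the lactone methylene of 20 by acyl activation and diazo transfer. The silyl ether comes from tertiary alcohol 19; it keeps the hydroxyl from quenching the enolate and the carbenoid.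

**19 ⇒ 7 + 18 (O1–CH2 ether bond).** Cutting the ether between O1 and the future C2 separates the two stereo-clusters completely, into diol lactone 7 and imidate 18. The union needs only mild acid, and the primary hydroxyl of 7 is far more reactive than the tertiary one.

**7 ⇒ 6 ⇒ 5.** The lactone C–O bond at the ring A benzylic carbon is formed by opening epoxide 6 with its own ester carbonyl, with inversion. This puts ring A trans to the CH2O arm, which is the exo position in the later bicycle. Epoxide 6 comes from allylic alcohol 5 by hydroxyl-directed asymmetric epoxidation, the single event that fixes C4. The benzylic centre made at the same time is sacrificial: it steers the key step and is erased by the final hydrogenolysis.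

**5 ⇒ 4 ⇒ 3 ⇒ 1 + 2.** The carbon chain is that of an arylidene succinate. Condensing aldehyde 1 with succinate 2 gives half-ester 3 with its two carboxyls already differentiated, so the conjugated one can be reduced (via 4) to the allylic alcohol.

**18 ⇒ 17 ⇒ 16 ⇒ 15 ⇒ 14.** These are protecting-group and oxidation-level changes. The ester of 14 is reduced early so that C3' can no longer epimerise, and the C5' carbon is unmasked last to carry the leaving group.

**14 ⇒ 13 (C2'–C3').** The cis ester is the kinetic product of a second carbenoid insertion, that of an aryl diazoacetate into the neighbouring benzylic ether C–H under a chiral dirhodium carboxylate. This sets both centres of the second cluster together.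

**13 ⇒ 12 ⇒ 11 ⇒ 10 ⇒ 8 + 9.** The diazoacetate is attached at the aryl iodide position of 12. The C5' carbon is the reduced and silylated aldehyde of iodophenol 8, and the aryl benzyl ether is made from 8 and benzylic alcohol 9.

## Alternatives that were turned down

**Alternative 1:** The C2'–aryl and C3'–carbonyl bonds of the dihydrobenzofuran are cut together. Forward, benzofuran A2 and aryl iodide A3 are combined under alkoxycarbonylation conditions with a zerovalent palladium catalyst and a chiral phosphine: syn arylpalladation of C2'=C3', then carbonylative capture of the benzylic palladium species, gives cis diester A1.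
- For: one catalytic step from flat precursors; cis follows from the syn addition; both the C3' and C5' carbons arrive in place. On step count for this half it beats steps 6 to 10.
- Against: the arylpalladium species would be carbonylated directly faster than it adds to an aromatic C2'=C3' bond; intermolecular, regio- and enantiocontrolled dearomative arylpalladation of benzofurans is not an established reaction class; the two esters of A1 must then be told apart.
- Comparison: it does not address the oxolane, where three of the five centres and the fully substituted carbon lie. The chosen route reaches the same kind of cis ester (14) by a known carbenoid insertion and keeps its one uncertain step for the harder ring.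

**Alternative 2:** The O1–C2 bond is cut, with hydride delivered to C2. Forward, γ-hydroxy aryl ketone A5 closes to its lactol, a Lewis acid ionises it, and a silane reduces the 2-aryl oxocarbenium ion to give A4.
- For: convergent and short after ring closure, with no sacrificial centre and no hydrogenolysis. Hydride would come from the face of the C4 hydroxyl, the more open one, so on facial bias it is not weaker.
- Against: C3 and C4 must first be set in an open chain where C3 is α to the ketone and β to a tertiary hydroxyl, inviting epimerisation, retro-aldol cleavage and dehydration. The electron-rich oxocarbenium ion can lose the C3 proton and then the C4 hydroxyl on the way to a furan. The Lewis acid also threatens C2' of the cis dihydrobenzofuran and the newly formed C2–O1 bond.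
- Comparison: the chosen route is longer at the end, but it forms C2 and C3 under neutral conditions, with C3 fixed by a ring fusion rather than by an enolisable centre.

**Alternative 3:** The C3'–C3a' bond is traced to an aryl shift. Forward, irradiation of diazoflavanone A7 in an alcohol triggers Wolff ring contraction, and the ketene is trapped as cis ester A6.
- For: the rearrangement is dependable, C2' is not touched by it, and protonation of the ketene adduct anti to the aryl should favour cis. It avoids the aryl iodide/diazoacetate coupling and is at least as robust there.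
- Against: the flavanone stereocentre can racemise by reversible ring opening at O1'–C2' under the basic conditions of diazo transfer; the cis/trans outcome rests on a protonation rather than a concerted event; the aryl bromide is photolabile; the bromide must later be converted to the C5' carbon in extra steps.
- Comparison: again the oxolane is left unsolved. The chosen route sets both dihydrobenzofuran centres in one concerted insertion with the C5' carbon already present, and spends its risk on the oxolane.

Key step: step 18

Remark: Rh2(S-PTTL)4, dirhodium tetrakis[N-phthaloyl-(S)-tert-leucinate], is assumed to give the (2R,3S) enantiomer of cis ester 14; if the sense of induction on this substrate is the opposite one, Rh2(R-PTTL)4 is used and nothing else changes.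

## Route

Step 1
Reactants: 1 4-(benzyloxy)-3-methoxybenzaldehyde; 2 dimethyl succinate
Product: 3 (3E)-4-(BnV)-3-(methoxycarbonyl)but-3-enoic acid
Conditions: NaOMe, MeOH, reflux; then aq. HCl
Reagents that add atoms: none
Why: Stobbe condensation; the succinate enolate adds to the aldehyde and the sequence ends with the conjugated ester kept, the CH2 arm as free acid and the aryl trans to the ester (E).

Step 2
Reactants: 3
Product: 4 4-tert-butyl 1-methyl (2E)-2-[(BnV)methylidene]butanedioate
Conditions: tert-butyl 2,2,2-trichloroacetimidate, CH2Cl2–cyclohexane, rt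
Reagents that add atoms: tert-butyl 2,2,2-trichloroacetimidate, CC(C)(C)OC(=N)C(Cl)(Cl)Cl
Why: Acid-promoted O-alkylation of the carboxylic acid by the imidate (tert-butyl esterification) without base, so the alkene neither moves nor isomerises; the two carboxyls are now chemically distinct.

Step 3
Reactants: 4
Product: 5 tert-butyl (3E)-4-(BnV)-3-(hydroxymethyl)but-3-enoate
Conditions: i-Bu2AlH (2.2 equiv), CH2Cl2, −78 °C; aq. potassium sodium tartrate
Reagents that add atoms: none
Why: Chemoselective hydride reduction; the methyl ester is reduced to the allylic alcohol at low temperature while the bulky tert-butyl ester is left, and that ester also resists lactonisation by the new hydroxyl.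

Step 4
Reactants: 5
Product: 6 tert-butyl 2-[(2S,3S)-3-(BnV)-2-(hydroxymethyl)oxiran-2-yl]acetate
Conditions: Ti(OiPr)4 (10 mol %), L-(+)-diethyl tartrate (12 mol %), t-BuOOH, 4 Å MS, CH2Cl2, −25 °C; crude product used at once
Reagents that add atoms: tert-butyl hydroperoxide, CC(C)(C)OO
Why: Sharpless asymmetric epoxidation of an E-trisubstituted allylic alcohol; L-(+)-tartrate delivers oxygen to the face that gives the (2S,3S)-epoxide, by analogy with E-cinnamyl alcohols, and this fixes the configuration of the future C4.

Step 5
Reactants: 6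
Product: 7 (4S,5R)-5-(BnV)-4-hydroxy-4-(hydroxymethyl)oxolan-2-one
Conditions: camphorsulfonic acid (10 mol %), CH2Cl2, 0 °C
Reagents that add atoms: none
Why: Acid-catalysed epoxide opening by the neighbouring ester carbonyl at the benzylic carbon, anti to the epoxide oxygen (inversion), with loss of the tert-butyl group; the tertiary C–O bond is not broken, so C4 keeps its configuration and ring A ends trans to the CH2OH arm.

Step 6
Reactants: 8 4-hydroxy-3-iodo-5-methoxybenzaldehyde (5-iodovanillin); 9 [4-(benzyloxy)-3-methoxyphenyl]methanol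
Product: 10 4-[(BnV)methoxy]-3-iodo-5-methoxybenzaldehyde
Conditions: PPh3, DIAD, THF, 0 °C to rt
Reagents that add atoms: none
Why: Mitsunobu etherification; the acidic iodophenol is O-alkylated by the activated benzylic alcohol under neutral conditions.

Step 7
Reactants: 10
Product: 11 {4-[(BnV)methoxy]-3-iodo-5-methoxyphenyl}methanol
Conditions: NaBH4, MeOH–THF, 0 °C
Reagents that add atoms: none
Why: Borohydride reduction of the aldehyde, which would otherwise react with the diazo ester and the carbenoid of steps 9 and 10.

Step 8
Reactants: 11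
Product: 12 tert-butyl({4-[(BnV)methoxy]-3-iodo-5-methoxyphenyl}methoxy)dimethylsilane
Conditions: t-BuMe2SiCl, imidazole, DMF, rt
Reagents that add atoms: tert-butyl(chloro)dimethylsilane, CC(C)(C)[Si](C)(C)Cl
Why: Standard silylation of a primary alcohol; the silyl ether is inert to carbenoids and orthogonal to the benzyl ethers.

Step 9
Reactants: 12
Product: 13 methyl 2-{2-[(BnV)methoxy]-5-({[tert-butyl(dimethyl)silyl]oxy}methyl)-3-methoxyphenyl}-2-diazoacetate
Conditions: Pd(PPh3)4 (5 mol %), Ag2CO3 (0.5 equiv), Et3N, methyl diazoacetate, toluene, rt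
Reagents that add atoms: methyl diazoacetate, COC(=O)C=[N+]=[N-]
Why: Palladium-catalysed cross-coupling of an aryl iodide with the C–H bond of an acceptor diazo ester; zerovalent palladium adds to the C–I bond, the silver salt takes up iodide, and the diazo group is retained at room temperature.

Step 10
Reactants: 13
Product: 14 methyl (2R,3S)-2-(BnV)-5-({[tert-butyl(dimethyl)silyl]oxy}methyl)-7-methoxy-2,3-dihydro-1-benzofuran-3-carboxylate (aryl and ester cis)
Conditions: Rh2(S-PTTL)4 (1 mol %), toluene, −78 to −40 °C
Reagents that add atoms: none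
Why: Enantioselective intramolecular 1,5 C–H insertion of a donor/acceptor rhodium carbenoid into the adjacent benzylic ether C–H bond, a known route to cis-2-aryl-2,3-dihydrobenzofuran-3-carboxylates; the concerted insertion leaves aryl and ester cis as the kinetic product, and the chiral carboxylate ligands set the absolute sense of C2' and C3' together.

Step 11
Reactants: 14
Product: 15 [(2R,3R)-2-(BnV)-5-({[tert-butyl(dimethyl)silyl]oxy}methyl)-7-methoxy-2,3-dihydro-1-benzofuran-3-yl]methanol
Conditions: i-Bu2AlH (3 equiv), CH2Cl2, −78 °C
Reagents that add atoms: none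
Why: Non-basic hydride reduction of the ester at low temperature, so the acidic benzylic C3'–H is not epimerised; once reduced, C3' is configurationally safe.

Step 12
Reactants: 15
Product: 16 [(DBF)methoxy](tert-butyl)dimethylsilane
Conditions: NaH, BnBr, Bu4NI (cat.), THF, 0 °C to rt
Reagents that add atoms: benzyl bromide, BrCc1ccccc1
Why: Williamson etherification of the primary alkoxide; no acidic C–H remains near the stereocentres.

Step 13
Reactants: 16
Product: 17 (DBF)methanol
Conditions: Bu4NF, THF, 0 °C
Reagents that add atoms: none
Why: Fluoride cleavage of the primary silyl ether; the benzyl ethers and the ring are untouched.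

Step 14
Reactants: 17
Product: 18 (DBF)methyl 2,2,2-trichloroacetimidate
Conditions: Cl3CCN, DBU (10 mol %), CH2Cl2, 0 °C; used fresh
Reagents that add atoms: trichloroacetonitrile, N#CC(Cl)(Cl)Cl
Why: Base-catalysed addition of the alcohol to trichloroacetonitrile gives an imidate that a weak acid can activate, which suits this electron-rich benzylic system.

Step 15
Reactants: 7; 18
Product: 19 (4S,5R)-5-(BnV)-4-hydroxy-4-{[(DBF)methoxy]methyl}oxolan-2-one
Conditions: pyridinium p-toluenesulfonate (10 mol %), CH2Cl2, 0 °C to rt
Reagents that add atoms: none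
Why: Acid-catalysed O-alkylation with a benzylic trichloroacetimidate; the primary hydroxyl of 7 reacts much faster than the hindered tertiary one, and the weak acid leaves the lactone, the benzylic ethers and the cis dihydrobenzofuran alone.

Step 16
Reactants: 19
Product: 20 (4S,5R)-5-(BnV)-4-{[(DBF)methoxy]methyl}-4-[(trimethylsilyl)oxy]oxolan-2-one
Conditions: N-(trimethylsilyl)imidazole, CH2Cl2, rt
Reagents that add atoms: N-(trimethylsilyl)imidazole, C[Si](C)(C)n1ccnc1
Why: Neutral silylation of a tertiary alcohol with the strongest common trimethylsilyl donor for hydroxyl groups; no acid is released.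

Step 17
Reactants: 20
Product: 22 (4S,5R)-5-(BnV)-3-diazo-4-{[(DBF)methoxy]methyl}-4-[(trimethylsilyl)oxy]oxolan-2-one, via alpha-trifluoroacetyl lactone 21 (not isolated)
Conditions: LiN(SiMe3)2, THF, −78 °C; CF3CO2CH2CF3, −78 °C; AcOH quench; then MsN3, Et3N, H2O (1 equiv), MeCN, rt
Reagents that add atoms: 2,2,2-trifluoroethyl trifluoroacetate, O=C(OCC(F)(F)F)C(F)(F)F (its acyl group is in 21 only); methanesulfonyl azide, CS(=O)(=O)N=[N+]=[N-]
Why: Detrifluoroacetylative diazo transfer; Claisen acylation of the lactone enolate at −78 °C makes the α-position acidic enough for Regitz-type diazo transfer, and the trifluoroacetyl group leaves with the sulfonamide. At this temperature β-silyloxy lactone enolates are known to be trapped faster than they eliminate.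

Step 18
Reactants: 22
Product: 23 (3R,3aS,6R,6aR)-3-(BnV)-6-(DBF)-3a-[(trimethylsilyl)oxy]tetrahydro-1H,3H-furo[3,4-c]furan-1-one (cis-fused; DBF aryl endo, ring A exo)
Conditions: Rh2(OAc)4 (2 mol %), CH2Cl2, reflux, slow addition of 22
Reagents that add atoms: none
Why: Rh2(OAc)4 takes N2 from 22 and leaves an electrophilic rhodium carbenoid at C3. The C2–H bond, five atoms away and activated by O1 and by electron-rich ring B, passes hydride character to the carbenoid carbon while the C2–C3 bond forms in one three-centre event, and the catalyst is released. This is the 1,5 C–H insertion of α-diazo-γ-butyrolactone carbenoids into benzylic ethers, an established route to endo-aryl furofuranones; only the silyloxy group on the ring-fusion carbon is new to the substrate. The oxolane closes as a five-membered ring through a chair-like six-membered array that includes the migrating hydrogen, and it can only be fused cis to the lactone. C3 is therefore set by the ring fusion: its hydrogen ends on the face of the C4 silyloxy group and its carbonyl arm cis to the ring A benzylic carbon, as the target requires. C2 is set in the same transition state: with the ring B aryl pseudo-equatorial it finishes on the concave face, cis to the C3 arm, and the exo position of ring A fixed in steps 4 and 5 keeps that face open. The step needs selectivity for this C–H bond over 1,2-migration from the fully substituted C4 (which has no hydrogen to shift), over the Si–CH3 and other ether C–H bonds and over attack on the arenes; the double activation and five-membered ring size of the C2–H insertion favour it, and slow addition limits carbene dimerisation.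

Step 19
Reactants: 23
Product: 24 (2R,3R,4S)-4-[(4-hydroxy-3-methoxyphenyl)methyl]-2-[(2R,3R)-2-(4-hydroxy-3-methoxyphenyl)-3-(hydroxymethyl)-7-methoxy-2,3-dihydro-1-benzofuran-5-yl]-4-[(trimethylsilyl)oxy]oxolane-3-carboxylic acid
Conditions: H2 (1 atm), 10 % Pd/C, EtOAc, rt, monitored and stopped at full conversion
Reagents that add atoms: none
Why: Catalytic hydrogenolysis removes the three benzyl ethers and cleaves the lactone C–O bond at the ring A benzylic carbon, which is an ester-type leaving group para to a freed phenol and so the most activated benzylic C–O bond left. The C2–O1 ether (no free para phenol) and the C2'–O1' aryl ether are much slower under these mild conditions; early loss of the silyl group here would not change the last two steps.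

Step 20
Reactants: 24
Product: 25 the C4 trimethylsilyl ether of 26: (2R,3R,4S)-configured oxolane with CH2OH on C3 and OSiMe3 on C4
Conditions: BH3·THF (excess), THF, 0 °C to rt; MeOH quench
Reagents that add atoms: none
Why: Borane reduces the carboxylic acid to the primary alcohol chemoselectively; phenols and alcohols only consume reagent as borates, which methanol releases, and C3 is not epimerised under these non-basic conditions.

Step 21
Reactants: 25
Product: 26 (2R,3R,4S)-4-[(4-hydroxy-3-methoxyphenyl)methyl]-2-[(2R,3R)-2-(4-hydroxy-3-methoxyphenyl)-3-(hydroxymethyl)-7-methoxy-2,3-dihydro-1-benzofuran-5-yl]-3-(hydroxymethyl)oxolan-4-ol (target; oxolane numbered as in the conventions)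
Conditions: NH4F, MeOH, rt
Reagents that add atoms: none
Why: Near-neutral fluoride cleavage of the tertiary trimethylsilyl ether; acid is avoided because the benzylic ethers at C2 and C2' of the free phenolic product would ionise.

## Compound list

1 | 4-(benzyloxy)-3-methoxybenzaldehyde | COc1cc(C=O)ccc1OCc1ccccc1 | starting material
2 | dimethyl succinate | COC(=O)CCC(=O)OC | starting material
3 | (3E)-4-(BnV)-3-(methoxycarbonyl)but-3-enoic acid | COc1cc(/C=C(\CC(=O)O)C(=O)OC)ccc1OCc1ccccc1 | intermediate
4 | 4-tert-butyl 1-methyl (2E)-2-[(BnV)methylidene]butanedioate | COc1cc(/C=C(\CC(=O)OC(C)(C)C)C(=O)OC)ccc1OCc1ccccc1 | intermediate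
5 | tert-butyl (3E)-4-(BnV)-3-(hydroxymethyl)but-3-enoate | COc1cc(/C=C(\CC(=O)OC(C)(C)C)CO)ccc1OCc1ccccc1 | intermediate
6 | tert-butyl 2-[(2S,3S)-3-(BnV)-2-(hydroxymethyl)oxiran-2-yl]acetate | COc1cc([C@@H]2O[C@]2(CO)CC(=O)OC(C)(C)C)ccc1OCc1ccccc1 | intermediate
7 | (4S,5R)-5-(BnV)-4-hydroxy-4-(hydroxymethyl)oxolan-2-one | COc1cc([C@@H]5[C@@](O)(CO)CC(=O)O5)ccc1OCc1ccccc1 | intermediate
8 | 4-hydroxy-3-iodo-5-methoxybenzaldehyde | COc1cc(C=O)cc(I)c1O | starting material
9 | [4-(benzyloxy)-3-methoxyphenyl]methanol | COc1cc(CO)ccc1OCc1ccccc1 | starting material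
10 | 4-[(BnV)methoxy]-3-iodo-5-methoxybenzaldehyde | COc1cc(C=O)cc(I)c1OCc1ccc(OCc2ccccc2)c(OC)c1 | intermediate
11 | {4-[(BnV)methoxy]-3-iodo-5-methoxyphenyl}methanol | COc1cc(CO)cc(I)c1OCc1ccc(OCc2ccccc2)c(OC)c1 | intermediate
12 | tert-butyl({4-[(BnV)methoxy]-3-iodo-5-methoxyphenyl}methoxy)dimethylsilane | COc1cc(CO[Si](C)(C)C(C)(C)C)cc(I)c1OCc1ccc(OCc2ccccc2)c(OC)c1 | intermediate
13 | methyl 2-{2-[(BnV)methoxy]-5-({[tert-butyl(dimethyl)silyl]oxy}methyl)-3-methoxyphenyl}-2-diazoacetate | COC(=O)C(=[N+]=[N-])c1cc(CO[Si](C)(C)C(C)(C)C)cc(OC)c1OCc1ccc(OCc2ccccc2)c(OC)c1 | intermediate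
14 | methyl (2R,3S)-2-(BnV)-5-({[tert-butyl(dimethyl)silyl]oxy}methyl)-7-methoxy-2,3-dihydro-1-benzofuran-3-carboxylate | CC(C)(C)[Si](C)(C)OCc1cc(OC)c2c(c1)[C@H](C(=O)OC)[C@H](c1ccc(OCc3ccccc3)c(OC)c1)O2 | intermediate
15 | [(2R,3R)-2-(BnV)-5-({[tert-butyl(dimethyl)silyl]oxy}methyl)-7-methoxy-2,3-dihydro-1-benzofuran-3-yl]methanol | CC(C)(C)[Si](C)(C)OCc1cc(OC)c2c(c1)[C@H](CO)[C@H](c1ccc(OCc3ccccc3)c(OC)c1)O2 | intermediate
16 | [(DBF)methoxy](tert-butyl)dimethylsilane | CC(C)(C)[Si](C)(C)OCc1cc(OC)c2c(c1)[C@H](COCc1ccccc1)[C@H](c1ccc(OCc3ccccc3)c(OC)c1)O2 | intermediate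
17 | (DBF)methanol | OCc1cc(OC)c2c(c1)[C@H](COCc1ccccc1)[C@H](c1ccc(OCc3ccccc3)c(OC)c1)O2 | intermediate
18 | (DBF)methyl 2,2,2-trichloroacetimidate | N=C(OCc1cc(OC)c2c(c1)[C@H](COCc1ccccc1)[C@H](c1ccc(OCc3ccccc3)c(OC)c1)O2)C(Cl)(Cl)Cl | intermediate
19 | (4S,5R)-5-(BnV)-4-hydroxy-4-{[(DBF)methoxy]methyl}oxolan-2-one | COc1cc([C@@H]5[C@@](O)(COCc3cc(OC)c4c(c3)[C@H](COCc3ccccc3)[C@H](c3ccc(OCc6ccccc6)c(OC)c3)O4)CC(=O)O5)ccc1OCc1ccccc1 | intermediate
20 | (4S,5R)-5-(BnV)-4-{[(DBF)methoxy]methyl}-4-[(trimethylsilyl)oxy]oxolan-2-one | COc1cc([C@@H]5[C@@](O[Si](C)(C)C)(COCc3cc(OC)c4c(c3)[C@H](COCc3ccccc3)[C@H](c3ccc(OCc6ccccc6)c(OC)c3)O4)CC(=O)O5)ccc1OCc1ccccc1 | intermediate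
21 | (4S,5R)-5-(BnV)-4-{[(DBF)methoxy]methyl}-3-(trifluoroacetyl)-4-[(trimethylsilyl)oxy]oxolan-2-one (C3 undefined, enolised) | COc1cc([C@@H]5[C@@](O[Si](C)(C)C)(COCc3cc(OC)c4c(c3)[C@H](COCc3ccccc3)[C@H](c3ccc(OCc6ccccc6)c(OC)c3)O4)C(C(=O)C(F)(F)F)C(=O)O5)ccc1OCc1ccccc1 | intermediate (not isolated)
22 | (4S,5R)-5-(BnV)-3-diazo-4-{[(DBF)methoxy]methyl}-4-[(trimethylsilyl)oxy]oxolan-2-one | COc1cc([C@@H]5[C@@](O[Si](C)(C)C)(COCc3cc(OC)c4c(c3)[C@H](COCc3ccccc3)[C@H](c3ccc(OCc6ccccc6)c(OC)c3)O4)C(=[N+]=[N-])C(=O)O5)ccc1OCc1ccccc1 | intermediate
23 | (3R,3aS,6R,6aR)-3-(BnV)-6-(DBF)-3a-[(trimethylsilyl)oxy]tetrahydro-1H,3H-furo[3,4-c]furan-1-one | COc1cc([C@@H]5[C@@]2(O[Si](C)(C)C)CO[C@@H](c3cc(OC)c4c(c3)[C@H](COCc3ccccc3)[C@H](c3ccc(OCc6ccccc6)c(OC)c3)O4)[C@H]2C(=O)O5)ccc1OCc1ccccc1 | intermediate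
24 | (2R,3R,4S)-4-[(4-hydroxy-3-methoxyphenyl)methyl]-2-[(2R,3R)-2-(4-hydroxy-3-methoxyphenyl)-3-(hydroxymethyl)-7-methoxy-2,3-dihydro-1-benzofuran-5-yl]-4-[(trimethylsilyl)oxy]oxolane-3-carboxylic acid | COc1cc(C[C@@]2(O[Si](C)(C)C)CO[C@@H](c3cc(OC)c4c(c3)[C@H](CO)[C@H](c3ccc(O)c(OC)c3)O4)[C@H]2C(=O)O)ccc1O | intermediate
25 | C4 trimethylsilyl ether of 26 | COc1cc(C[C@@]2(O[Si](C)(C)C)CO[C@@H](c3cc(OC)c4c(c3)[C@H](CO)[C@H](c3ccc(O)c(OC)c3)O4)[C@H]2CO)ccc1O | intermediate
26 | (2R,3R,4S)-4-[(4-hydroxy-3-methoxyphenyl)methyl]-2-[(2R,3R)-2-(4-hydroxy-3-methoxyphenyl)-3-(hydroxymethyl)-7-methoxy-2,3-dihydro-1-benzofuran-5-yl]-3-(hydroxymethyl)oxolan-4-ol | COc1cc(C[C@@]2(O)CO[C@@H](c3cc(OC)c4c(c3)[C@H](CO)[C@H](c3ccc(O)c(OC)c3)O4)[C@H]2CO)ccc1O | target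

## Step count and least certain steps

Total: 21 steps. Longest linear sequence: 16 steps (steps 6 to 14, then 15 to 21). The other branch is 12 steps (steps 1 to 5, then 15 to 21).

**Step 18 (key step).** The silyloxy oxygen on C4 can push a C4 substituent onto the carbenoid carbon (1,2-migration) in competition with insertion, and the insertion could also place the aryl on the convex face. Fallback, from 7 and 17, returning at 23: alcohol 17 is oxidised (TEMPO, PhI(OAc)2, MeCN–H2O) to the carboxylic acid F1. F1 acylates the primary hydroxyl of 7 (EDC·HCl, DMAP) to give aroyl ester F2, and the tertiary hydroxyl is silylated (N-(trimethylsilyl)imidazole) to give F3. LiN(SiMe3)2 at −78 °C then makes the lactone enolate, which attacks the neighbouring ester carbonyl (intramolecular Claisen-type acyl transfer from oxygen to C3) and gives the bicyclic lactol F4 after work-up. Et3SiH with catalytic Me3SiOTf at −78 °C reduces F4 through its oxocarbenium ion from the convex face, which puts the aryl on the concave face and gives 23.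

**Step 17.** The hindered enolate may lose the β-silanolate by elimination or fail to undergo C-acylation at the neopentyl-like position. Fallback, from 19, returning at 22: 19 is converted to its alkoxide–enolate dianion (2.2 equiv LiN(SiMe3)2), whose alkoxide cannot leave. The same trifluoroacetylation and diazo transfer then give the α-diazo-β-hydroxy lactone F5, which is silylated with N-(trimethylsilyl)imidazole to give 22.

**Step 19.** Hydrogenolysis may stall at the hindered lactone C–O bond, and pushing it may begin to cleave the C2–O1 or C2'–O1' benzylic bonds. Fallback, from 23, returning at 24: the hydrogenolysis is run only as far as removal of the benzyl ethers, giving the phenolic lactone F6. NaBH4 in aqueous NaOH–THF (0 °C to rt) then lets the ring A phenoxide expel the lactone carboxylate by 1,6-elimination with hydride capture at the benzylic carbon in the same pot; acidification gives 24.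

**Step 10.** Enantioselection may be insufficient on this substituted substrate or of the opposite sense, and the cis ester may partly epimerise on handling. Fallback, from 14, returning at 19: scalemic material is taken through steps 11 to 14 unchanged, and enantiopure 7 serves as the resolving partner in step 15. The minor enantiomer of 18 then appears as diastereomer F7, which is removed by chromatography or crystallisation at the stage of 19.

**Step 9.** Oxidative addition next to the ortho alkoxy group may be slow, and the diazo ester may lose nitrogen at palladium before coupling. Fallback, from 12, returning at 13: Negishi-type coupling with the Reformatsky reagent BrZnCH2CO2Me (Pd2(dba)3, XPhos, THF) gives methyl arylacetate F8, and Regitz diazo transfer (4-acetamidobenzenesulfonyl azide, DBU, MeCN) gives 13.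

**Step 15.** The imidate may rearrange to the amide, and the acid may ionise the benzylic C–O bonds (loss of configuration at C2' or at the lactone C5). Fallback, from 17, returning at 19: CBr4 and PPh3 convert 17 to the benzylic bromide F9, which alkylates the primary hydroxyl of 7 under Ag2O (CH2Cl2, 4 Å MS, rt) without acid to give 19.

## Further compounds

F1 | step 18 | (2R,3R)-3-[(benzyloxy)methyl]-2-[4-(benzyloxy)-3-methoxyphenyl]-7-methoxy-2,3-dihydro-1-benzofuran-5-carboxylic acid | OC(=O)c1cc(OC)c2c(c1)[C@H](COCc1ccccc1)[C@H](c1ccc(OCc3ccccc3)c(OC)c1)O2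
F2 | step 18 | [(3S,4R... written as (4S,5R)-5-(BnV)-4-hydroxy-2-oxooxolan-4-yl]methyl ester of F1 | COc1cc([C@@H]5[C@@](O)(COC(=O)c3cc(OC)c4c(c3)[C@H](COCc3ccccc3)[C@H](c3ccc(OCc6ccccc6)c(OC)c3)O4)CC(=O)O5)ccc1OCc1ccccc1
F3 | step 18 | trimethylsilyl ether of F2 at the tertiary hydroxyl | COc1cc([C@@H]5[C@@](O[Si](C)(C)C)(COC(=O)c3cc(OC)c4c(c3)[C@H](COCc3ccccc3)[C@H](c3ccc(OCc6ccccc6)c(OC)c3)O4)CC(=O)O5)ccc1OCc1ccccc1
F4 | step 18 | bicyclic lactol: 23 with a hydroxyl in place of hydrogen on the DBF-bearing carbon (that carbon undefined) | COc1cc([C@@H]5[C@@]2(O[Si](C)(C)C)COC(O)(c3cc(OC)c4c(c3)[C@H](COCc3ccccc3)[C@H](c3ccc(OCc6ccccc6)c(OC)c3)O4)[C@H]2C(=O)O5)ccc1OCc1ccccc1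
F5 | step 17 | (4S,5R)-5-(BnV)-3-diazo-4-hydroxy-4-{[(DBF)methoxy]methyl}oxolan-2-one | COc1cc([C@@H]5[C@@](O)(COCc3cc(OC)c4c(c3)[C@H](COCc3ccccc3)[C@H](c3ccc(OCc6ccccc6)c(OC)c3)O4)C(=[N+]=[N-])C(=O)O5)ccc1OCc1ccccc1
F6 | step 19 | 23 with all three benzyl ethers cleaved (two phenols and the C3' CH2OH free, lactone intact) | COc1cc([C@@H]5[C@@]2(O[Si](C)(C)C)CO[C@@H](c3cc(OC)c4c(c3)[C@H](CO)[C@H](c3ccc(O)c(OC)c3)O4)[C@H]2C(=O)O5)ccc1O
F7 | step 10 | diastereomer of 19 with the (2S,3S)-dihydrobenzofuran | COc1cc([C@@H]5[C@@](O)(COCc3cc(OC)c4c(c3)[C@@H](COCc3ccccc3)[C@@H](c3ccc(OCc6ccccc6)c(OC)c3)O4)CC(=O)O5)ccc1OCc1ccccc1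
F8 | step 9 | methyl 2-{2-[(BnV)methoxy]-5-({[tert-butyl(dimethyl)silyl]oxy}methyl)-3-methoxyphenyl}acetate | COC(=O)Cc1cc(CO[Si](C)(C)C(C)(C)C)cc(OC)c1OCc1ccc(OCc2ccccc2)c(OC)c1
F9 | step 15 | (2R,3R)-3-[(benzyloxy)methyl]-2-[4-(benzyloxy)-3-methoxyphenyl]-5-(bromomethyl)-7-methoxy-2,3-dihydro-1-benzofuran | BrCc1cc(OC)c2c(c1)[C@H](COCc1ccccc1)[C@H](c1ccc(OCc3ccccc3)c(OC)c1)O2
A1 | alternative 1 | dimethyl (2R,3S)-2-[4-(benzyloxy)-3-methoxyphenyl]-7-methoxy-2,3-dihydro-1-benzofuran-3,5-dicarboxylate | COC(=O)c1cc(OC)c2c(c1)[C@H](C(=O)OC)[C@H](c1ccc(OCc3ccccc3)c(OC)c1)O2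
A2 | alternative 1 | methyl 7-methoxy-1-benzofuran-5-carboxylate | COC(=O)c1cc(OC)c2occc2c1
A3 | alternative 1 | 1-(benzyloxy)-4-iodo-2-methoxybenzene | COc1cc(I)ccc1OCc1ccccc1
A4 | alternative 2 | 26 with both phenols and both primary alcohols as tert-butyldimethylsilyl ethers | COc1cc(C[C@@]2(O)CO[C@@H](c3cc(OC)c4c(c3)[C@H](CO[Si](C)(C)C(C)(C)C)[C@H](c3ccc(O[Si](C)(C)C(C)(C)C)c(OC)c3)O4)[C@H]2CO[Si](C)(C)C(C)(C)C)ccc1O[Si](C)(C)C(C)(C)C
A5 | alternative 2 | open-chain γ-hydroxy aryl ketone corresponding to A4 (C2 as ketone, C5 hydroxyl free) | COc1cc(C[C@@](O)(CO)[C@H](CO[Si](C)(C)C(C)(C)C)C(=O)c3cc(OC)c4c(c3)[C@H](CO[Si](C)(C)C(C)(C)C)[C@H](c3ccc(O[Si](C)(C)C(C)(C)C)c(OC)c3)O4)ccc1O[Si](C)(C)C(C)(C)C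
A6 | alternative 3 | methyl (2R,3S)-2-[4-(benzyloxy)-3-methoxyphenyl]-5-bromo-7-methoxy-2,3-dihydro-1-benzofuran-3-carboxylate | Brc1cc(OC)c2c(c1)[C@H](C(=O)OC)[C@H](c1ccc(OCc3ccccc3)c(OC)c1)O2
A7 | alternative 3 | (2S)-2-[4-(benzyloxy)-3-methoxyphenyl]-6-bromo-3-diazo-8-methoxy-2,3-dihydro-4H-chromen-4-one | Brc1cc(OC)c2c(c1)C(=O)C(=[N+]=[N-])[C@H](c1ccc(OCc3ccccc3)c(OC)c1)O2
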